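**Plan**

- Locants: C1 = carbonyl carbon on ring A (4-methoxyphenyl), C2 = CH bearing ring B (phenyl), C3 = CH bearing the carboxamide, C4 = carbonyl carbon on ring C (2-hydroxy-4,6-dimethoxyphenyl).
- Retrosynthesis: re-benzylate the ring C phenol, reduce C4 to a carbinol, cut the amide C–N back to an acyl oxazolidinone, cut C3–C4 (aldol), then cut C1–C2 and C2–C3 together so that C2 leaves as a benzylidene unit.
- Enabling feature: without C2, C1 and the C3 carboxyl carbon are 1,3-related carbonyls on ring A's side chain, a (4-methoxybenzoyl)acetyl unit. A zinc carbenoid can therefore place C2 between C1 and C3 and leave C3 as an enolate ready for C4.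
- Forward: β-keto imide 6, diiodide 9 and aldehyde 11 are joined in one flask (C2–C3, C1–C2, then C3–C4; the chain stays open and no ring is kept), followed by amide exchange, C4 oxidation and debenzylation.
- Stereochemistry: the 4-benzyloxazolidinone auxiliary is meant to set C2 (R) in the insertion and C3 (R) in the aldol; the C4 carbinol centre is erased by oxidation.

Key step: step 5

Assumption: C3 of the target is the exchangeable methine of a 1,3-dicarbonyl unit and the (2R,3R) arrangement is taken to be its more stable epimer, so a C3 mixture at the stage of 18 would be returned to it by brief exposure to Et3N in CH2Cl2, a base too weak to touch C2.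

**Route**

Step 1
Reactants: 1 4-methoxybenzoyl chloride; 2 Meldrum's acid (2,2-dimethyl-1,3-dioxane-4,6-dione)
Product: 3 5-[hydroxy(4-methoxyphenyl)methylidene]-2,2-dimethyl-1,3-dioxane-4,6-dione
Conditions: pyridine (2.2 equiv), CH2Cl2, 0 °C to rt
Reagents that add atoms: none
Why: C-acylation of the doubly activated methylene of Meldrum's acid by the aroyl chloride with pyridine as base is the standard entry to acyl Meldrum's acids, which rest as the hydrogen-bonded enol.

Step 2
Reactants: 3 5-[hydroxy(4-methoxyphenyl)methylidene]-2,2-dimethyl-1,3-dioxane-4,6-dione; 4 4-benzyl-1,3-oxazolidin-2-one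
Product: 6 4-benzyl-3-[3-(4-methoxyphenyl)-3-oxopropanoyl]-1,3-oxazolidin-2-one, via aroylketene 5 (not isolated)
Conditions: toluene, 110 °C
Reagents that add atoms: none
Why: Thermal cycloreversion of the acyl Meldrum's acid expels acetone and CO2 to give aroylketene 5, which N-acylates the oxazolidinone (acylketene trapping) without touching the auxiliary stereocentre.

Step 3
Reactants: 7 benzal chloride (α,α-dichlorotoluene)
Product: 9 α,α-diiodotoluene, via α-chloro-α-iodotoluene 8 (not isolated)
Conditions: NaI (4 equiv), acetone, rt to 40 °C, dark; used at once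
Reagents that add atoms: sodium iodide, [Na+].[I-]
Why: Twofold Finkelstein halide exchange at the benzylic carbon, pulled forward by precipitation of NaCl from acetone, should give the light-sensitive diiodide.

Step 4
Reactants: 10 2-hydroxy-4,6-dimethoxybenzaldehyde
Product: 11 2-(benzyloxy)-4,6-dimethoxybenzaldehyde
Conditions: BnBr, K2CO3, DMF, 50 °C
Reagents that add atoms: benzyl bromide, BrCc1ccccc1
Why: Williamson etherification of the phenoxide; the benzyl ether hides the acidic phenol from Et2Zn and can be removed at the end without acid or base.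

Step 5
Reactants: 6 4-benzyl-3-[3-(4-methoxyphenyl)-3-oxopropanoyl]-1,3-oxazolidin-2-one; 9 α,α-diiodotoluene; 11 2-(benzyloxy)-4,6-dimethoxybenzaldehyde
Product: 15 4-benzyl-3-{(2R,3R)-2-[(R)-[2-(benzyloxy)-4,6-dimethoxyphenyl](hydroxy)methyl]-4-(4-methoxyphenyl)-4-oxo-3-phenylbutanoyl}-1,3-oxazolidin-2-one, via ethylzinc enolate 12 (not isolated), via zinc cyclopropanolate 13 (not isolated), via homologated zinc enolate 14 (not isolated)
Conditions: Et2Zn (5 equiv), 9 (4 equiv), CH2Cl2, 0 °C; add 6, 0 °C to rt; then 11 (1.5 equiv), 0 °C to rt; sat. aq NH4Cl; Et3N-deactivated silica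
Reagents that add atoms: none
Why: Proposed new method: Et2Zn turns 6 into the chelated ethylzinc enolate 12, the benzylidene carbenoid EtZnCH(I)Ph formed from Et2Zn and 9 cyclopropanates its C1=C3 bond in two stages (C2–C3 first, then C1–C2), the donor–acceptor cyclopropanolate 13 opens at the old C1–C3 bond to the homologated zinc enolate 14, and 14 adds to aldehyde 11 (C3–C4). The closest known reaction type is the zinc carbenoid chain extension of β-keto esters, amides and imides with tandem aldol capture, together with the use of the benzylidene carbenoid on β-keto esters; what is untested is control of the inserted carbon by an imide auxiliary. The only ring closed is the transient cyclopropane, by 3-exo-trig attack of the benzylic carbon–zinc bond on the C1 carbonyl, and it does not survive into 15. C2 should be set by the auxiliary, its enantiomer chosen for the (2R,3R) series: with zinc bridging the C1 oxygen and the acyl oxygen the oxazolidinone lies dipole-opposed, its benzyl group screens one face of C3 so that C2–C3 forms on the other, and oxygen-directed delivery places the phenyl group on the cyclopropane face remote from the two zinc-bound oxygens, which becomes (2R) when C3 returns to sp2. C3 and C4 are expected to follow from a closed chair transition state of the Z enolate on the same open face (syn aldol, 3R and 4R), C3 being further secured by its later lability and C4 being removed in step 7. The step needs insertion only between C1 and C3 and no loss of the new C2–H: the aryl ketone is the sole carbonyl electrophilic enough for the ring closure, and the zinc enolate is too weakly basic to epimerise C2.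

Step 6
Reactants: 15 4-benzyl-3-{(2R,3R)-2-[(R)-[2-(benzyloxy)-4,6-dimethoxyphenyl](hydroxy)methyl]-4-(4-methoxyphenyl)-4-oxo-3-phenylbutanoyl}-1,3-oxazolidin-2-one; 16 N-(4-aminobutyl)benzamide
Product: 17 (2R,3R)-N-(4-benzamidobutyl)-2-[(R)-[2-(benzyloxy)-4,6-dimethoxyphenyl](hydroxy)methyl]-4-(4-methoxyphenyl)-4-oxo-3-phenylbutanamide
Conditions: 16 (3 equiv), AlMe3 (6 equiv), CH2Cl2, 0 °C to rt; then 15, 0 °C to rt; aq KNaC4H4O6 (potassium sodium tartrate)
Reagents that add atoms: none
Why: Weinreb-type aluminium amide transamidation, in which the C4 hydroxyl becomes an aluminium alkoxide that activates the exocyclic imide carbonyl so that the amide forms and auxiliary 4 is released, under non-basic conditions that should leave C2 and C3 alone.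

Step 7
Reactants: 17 (2R,3R)-N-(4-benzamidobutyl)-2-[(R)-[2-(benzyloxy)-4,6-dimethoxyphenyl](hydroxy)methyl]-4-(4-methoxyphenyl)-4-oxo-3-phenylbutanamide
Product: 18 (2R,3R)-N-(4-benzamidobutyl)-2-[2-(benzyloxy)-4,6-dimethoxybenzoyl]-4-(4-methoxyphenyl)-4-oxo-3-phenylbutanamide
Conditions: Dess–Martin periodinane (1.5 equiv), pyridine (5 equiv), CH2Cl2, 0 °C to rt; aq NaHCO3
Reagents that add atoms: none
Why: Dess–Martin oxidation of the secondary benzylic carbinol (reached through the open form of any hemiketal with the C1 ketone) should give the C4 ketone and remove the C4 stereocentre, with the pyridine buffer guarding the 1,4-diketone against acid-induced furan formation and C3 keeping the configuration set in step 5.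

Step 8
Reactants: 18 (2R,3R)-N-(4-benzamidobutyl)-2-[2-(benzyloxy)-4,6-dimethoxybenzoyl]-4-(4-methoxyphenyl)-4-oxo-3-phenylbutanamide
Product: 19 (2R,3R)-N-(4-benzamidobutyl)-2-(2-hydroxy-4,6-dimethoxybenzoyl)-4-(4-methoxyphenyl)-4-oxo-3-phenylbutanamide (CNP0208962.1)
Conditions: H2 (1 atm), Pd/C (10 wt %), EtOAc, rt
Reagents that add atoms: none
Why: Hydrogenolysis of the aryl benzyl ether over palladium on carbon under neutral conditions should free the phenol, which then hydrogen-bonds to the C4 ketone, without disturbing C2, C3 or the aryl ketones.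

**Compound list**

1 | 4-methoxybenzoyl chloride | COc1ccc(cc1)C(Cl)=O | starting material
2 | Meldrum's acid (2,2-dimethyl-1,3-dioxane-4,6-dione) | CC1(C)OC(=O)CC(=O)O1 | starting material
3 | 5-[hydroxy(4-methoxyphenyl)methylidene]-2,2-dimethyl-1,3-dioxane-4,6-dione | COc1ccc(cc1)C(O)=C1C(=O)OC(C)(C)OC1=O | intermediate
4 | 4-benzyl-1,3-oxazolidin-2-one (one enantiomer; its hand is not drawn here or in 6 and 12–15) | O=C1NC(Cc2ccccc2)CO1 | starting material
5 | (4-methoxybenzoyl)ketene, 3-(4-methoxyphenyl)-3-oxoprop-1-en-1-one, formed in the flask | COc1ccc(cc1)C(=O)C=C=O | intermediate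
6 | 4-benzyl-3-[3-(4-methoxyphenyl)-3-oxopropanoyl]-1,3-oxazolidin-2-one | COc1ccc(cc1)C(=O)CC(=O)N1C(Cc2ccccc2)COC1=O | intermediate
7 | benzal chloride (α,α-dichlorotoluene) | ClC(Cl)c1ccccc1 | starting material
8 | α-chloro-α-iodotoluene, formed in the flask | ClC(I)c1ccccc1 | intermediate
9 | α,α-diiodotoluene | IC(I)c1ccccc1 | intermediate
10 | 2-hydroxy-4,6-dimethoxybenzaldehyde | COc1cc(O)c(C=O)c(OC)c1 | starting material
11 | 2-(benzyloxy)-4,6-dimethoxybenzaldehyde | COc1cc(OC)c(C=O)c(OCc2ccccc2)c1 | intermediate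
12 | ethylzinc (Z)-enolate of 6, zinc on the C1 oxygen, formed in the flask | CC[Zn]O/C(=C\C(=O)N1C(Cc2ccccc2)COC1=O)c1ccc(OC)cc1 | intermediate
13 | ethylzinc (1R,2R,3S)-3-[(4-benzyl-2-oxo-1,3-oxazolidin-3-yl)carbonyl]-1-(4-methoxyphenyl)-2-phenylcyclopropan-1-olate (O and acyl cis, phenyl trans to both), formed in the flask | CC[Zn]O[C@]1(c2ccc(OC)cc2)[C@@H](c2ccccc2)[C@@H]1C(=O)N1C(Cc2ccccc2)COC1=O | intermediate
14 | ethylzinc (Z)-enolate of 4-benzyl-3-[(3R)-4-(4-methoxyphenyl)-4-oxo-3-phenylbutanoyl]-1,3-oxazolidin-2-one, formed in the flask | CC[Zn]O/C(=C\[C@H](c1ccccc1)C(=O)c1ccc(OC)cc1)N1C(Cc2ccccc2)COC1=O | intermediate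
15 | 4-benzyl-3-{(2R,3R)-2-[(R)-[2-(benzyloxy)-4,6-dimethoxyphenyl](hydroxy)methyl]-4-(4-methoxyphenyl)-4-oxo-3-phenylbutanoyl}-1,3-oxazolidin-2-one | COc1ccc(C(=O)[C@@H](c2ccccc2)[C@@H](C(=O)N2C(Cc3ccccc3)COC2=O)[C@@H](O)c2c(OCc3ccccc3)cc(OC)cc2OC)cc1 | intermediate
16 | N-(4-aminobutyl)benzamide | NCCCCNC(=O)c1ccccc1 | starting material
17 | (2R,3R)-N-(4-benzamidobutyl)-2-[(R)-[2-(benzyloxy)-4,6-dimethoxyphenyl](hydroxy)methyl]-4-(4-methoxyphenyl)-4-oxo-3-phenylbutanamide | COc1ccc(C(=O)[C@@H](c2ccccc2)[C@@H](C(=O)NCCCCNC(=O)c2ccccc2)[C@@H](O)c2c(OCc3ccccc3)cc(OC)cc2OC)cc1 | intermediate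
18 | (2R,3R)-N-(4-benzamidobutyl)-2-[2-(benzyloxy)-4,6-dimethoxybenzoyl]-4-(4-methoxyphenyl)-4-oxo-3-phenylbutanamide | COc1ccc(C(=O)[C@@H](c2ccccc2)[C@@H](C(=O)NCCCCNC(=O)c2ccccc2)C(=O)c2c(OCc3ccccc3)cc(OC)cc2OC)cc1 | intermediate
19 | (2R,3R)-N-(4-benzamidobutyl)-2-(2-hydroxy-4,6-dimethoxybenzoyl)-4-(4-methoxyphenyl)-4-oxo-3-phenylbutanamide (CNP0208962.1) | COc1ccc(C(=O)[C@@H](c2ccccc2)[C@@H](C(=O)NCCCCNC(=O)c2ccccc2)C(=O)c2c(O)cc(OC)cc2OC)cc1 | target

**Step count and risks**

Total step count: 8. Longest linear sequence: 6 steps (1, 2, 5, 6, 7, 8).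

Steps most likely to fail:

1. Step 5. What may go wrong is weak facial discrimination at C2 during the insertion, or an aldol addition too slow to compete with protonation because the aldehyde is electron-rich and flanked by two ortho substituents. The fallback uses known chemistry, sets out from commercial (R)-4-benzyl-1,3-oxazolidin-2-one F5 and comes back to the route at 17. Oxazolidinone F5 is N-acylated (n-BuLi, bromoacetyl bromide, THF, −78 °C) to (R)-4-benzyl-3-(bromoacetyl)-1,3-oxazolidin-2-one F1. The lithium enolate of commercial 1-(4-methoxyphenyl)-2-phenylethan-1-one (LiN(SiMe3)2, THF, −78 °C) is alkylated by F1, which makes C2–C3 and should give (R)-4-benzyl-3-[(3R)-4-(4-methoxyphenyl)-4-oxo-3-phenylbutanoyl]-1,3-oxazolidin-2-one F2 together with its C2 epimer, (R)-4-benzyl-3-[(3S)-4-(4-methoxyphenyl)-4-oxo-3-phenylbutanoyl]-1,3-oxazolidin-2-one F3. The two are diastereomers, so they are separated by chromatography or crystallisation, and F3 is recycled by DBU-mediated epimerisation at its ketone α-carbon. An Evans syn aldol of F2 with 11 (Bu2BOTf, iPr2NEt, CH2Cl2, −78 to 0 °C), in which the imide should be enolised in preference to the hindered tertiary ketone α-position, then makes C3–C4 and delivers aldol F6, which is converted into 17 as in step 6.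

2. Step 6. What may go wrong is ionisation or retro-aldol cleavage of the electron-rich benzylic aluminium alkoxide, or attack at the ring carbonyl of the crowded imide. The fallback sets out from 15 and comes back at 17. Hydroperoxide cleavage of the imide (LiOH, H2O2, THF–H2O, 0 °C) should give (2R,3R)-2-[(R)-[2-(benzyloxy)-4,6-dimethoxyphenyl](hydroxy)methyl]-4-(4-methoxyphenyl)-4-oxo-3-phenylbutanoic acid F4 with recovery of 4. The acid is kept cold and coupled at once with 16 (EDC·HCl, HOBt, iPr2NEt, CH2Cl2–DMF, 0 °C to rt) to 17.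

3. Step 8. What may go wrong is hydrogenation of the C1 aryl ketone competing with cleavage of the hindered benzyl ether. The fallback sets out from 18 and comes back at 19. It replaces the reductive cleavage by a Lewis-acid dealkylation assisted by the neighbouring C4 carbonyl (BCl3, pentamethylbenzene as benzyl cation trap, CH2Cl2, −78 °C), at which temperature the methyl ethers and the 1,4-diketone should survive; it makes no new compound (F0).

Further compounds
F1 | step 5 | (R)-4-benzyl-3-(bromoacetyl)-1,3-oxazolidin-2-one | BrCC(=O)N1[C@H](Cc2ccccc2)COC1=O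
F2 | step 5 | (R)-4-benzyl-3-[(3R)-4-(4-methoxyphenyl)-4-oxo-3-phenylbutanoyl]-1,3-oxazolidin-2-one | COc1ccc(cc1)C(=O)[C@@H](c1ccccc1)CC(=O)N1[C@H](Cc2ccccc2)COC1=O
F3 | step 5 | (R)-4-benzyl-3-[(3S)-4-(4-methoxyphenyl)-4-oxo-3-phenylbutanoyl]-1,3-oxazolidin-2-one | COc1ccc(cc1)C(=O)[C@H](c1ccccc1)CC(=O)N1[C@H](Cc2ccccc2)COC1=O
F4 | step 6 | (2R,3R)-2-[(R)-[2-(benzyloxy)-4,6-dimethoxyphenyl](hydroxy)methyl]-4-(4-methoxyphenyl)-4-oxo-3-phenylbutanoic acid | COc1ccc(C(=O)[C@@H](c2ccccc2)[C@@H](C(=O)O)[C@@H](O)c2c(OCc3ccccc3)cc(OC)cc2OC)cc1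
F5 | step 5 | (R)-4-benzyl-1,3-oxazolidin-2-one | O=C1N[C@H](Cc2ccccc2)CO1
F6 | step 5 | (R)-4-benzyl-3-{(2R,3R)-2-[(R)-[2-(benzyloxy)-4,6-dimethoxyphenyl](hydroxy)methyl]-4-(4-methoxyphenyl)-4-oxo-3-phenylbutanoyl}-1,3-oxazolidin-2-one | COc1ccc(C(=O)[C@@H](c2ccccc2)[C@@H](C(=O)N2[C@H](Cc3ccccc3)COC2=O)[C@@H](O)c2c(OCc3ccccc3)cc(OC)cc2OC)cc1
F0 | step 8 | none | none
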